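**Plan**
- Cuts: C2–C1' (ring B onto a chromone), the C2 carbon of ring C (a one-carbon unit on an acetophenone), both C=C-forming bonds of the prenyl arm, and finally the benzylic CH2–CH bond together with one ring A O–C bond.
- Enabling feature: the CH2 on C8 of ring A lies between the oxygens on C7 and C8a, so it is the exocyclic carbon of an ortho-quinone methide. The unit CH(prenyl)–CH(CH3)–CH2OH is C4–C3–C2–O1 of 3-methyl-2,3-dihydrofuran, and the first prenyl carbon is its C5.
- Forward order: dihydrofuran plus the phloroacetophenone Mannich base close a pyran ring (furo[2,3-b]chromene acetal). The acetal is opened as a dithiane, the OH groups are protected, and the aldehyde is released and extended by two Wittig reactions. Ring C is then built as a chromone, ring B is added, and all protecting groups are removed.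
- Stereochemistry: the CH3-bearing carbon comes from methyl (S)-3-hydroxy-2-methylpropanoate. The prenyl-bearing carbon comes from addition anti to that methyl group in the cycloaddition. C2 comes from a chiral rhodium catalyst.

Key step: step 7

Assumption: the cycloadduct is drawn as the isomer closed through the ring A oxygen para to the acetyl group (the ortho-closed isomer would be opened to the same dithiane one step later), and the (S)-configured biaryl bisphosphine, which turns cyclohex-2-enone into (S)-3-arylcyclohexanones, is taken to attack the spatially equivalent chromone face, which is 2S by the CIP rules.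

**Step 1**
Reactants: 1 methyl (S)-3-hydroxy-2-methylpropanoate
Product: 2 methyl (S)-2-methyl-3-(trityloxy)propanoate
Conditions: TrCl (1.1 equiv), Et3N, DMAP (cat.), CH2Cl2, rt
Reagents that add atoms: trityl chloride, ClC(c1ccccc1)(c1ccccc1)c1ccccc1
Why: Tritylation (SN1-type O-alkylation) takes the primary alcohol without touching the α-stereocentre and gives a heavy carrier whose cleavage product stays behind when the volatile furans are distilled later.

**Step 2**
Reactants: 2 methyl (S)-2-methyl-3-(trityloxy)propanoate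
Product: 3 (S)-2-methyl-3-(trityloxy)propanal
Conditions: i-Bu2AlH (1.05 equiv), CH2Cl2, −78 °C; MeOH, then aq. potassium sodium tartrate
Reagents that add atoms: none
Why: Partial ester reduction stops at the aluminium hemiacetal at low temperature, the standard access to this configurationally sensitive aldehyde, which is used at once.

**Step 3**
Reactants: 3 (S)-2-methyl-3-(trityloxy)propanal
Product: 4 (R)-4-methoxy-2-methylbut-3-enyl trityl ether (E/Z mixture)
Conditions: MeOCH2PPh3Cl, KOt-Bu, THF, 0 °C; then 3, −78 → 0 °C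
Reagents that add atoms: (methoxymethyl)triphenylphosphonium chloride, COC[P+](c1ccccc1)(c1ccccc1)c1ccccc1.[Cl-]
Why: Wittig methoxymethylenation adds the missing carbon as an enol ether, and the preformed ylide olefinates faster than it enolises the aldehyde, so the centre is kept (the descriptor changes to R only through CIP priorities).

**Step 4**
Reactants: 4 (R)-4-methoxy-2-methylbut-3-enyl trityl ether
Product: 5 (4R)-2-methoxy-4-methyltetrahydrofuran (anomer mixture)
Conditions: p-TsOH·H2O (5 mol %), MeOH, rt; K2CO3, filter, fractional distillation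
Reagents that add atoms: methanol, CO
Why: Acid-catalysed methanolysis removes the trityl group as its cation, and the freed alcohol adds to the protonated enol ether (5-exo-trig acetalisation) to give the five-membered methyl acetal.

**Step 5**
Reactants: 5 (4R)-2-methoxy-4-methyltetrahydrofuran
Product: 6 (R)-3-methyl-2,3-dihydrofuran
Conditions: p-TsOH (1 mol %), neat, 150–170 °C bath, distil into a receiver holding K2CO3; cold brine wash, redistil
Reagents that add atoms: none
Why: Acid-catalysed acetal cracking (1,2-elimination of methanol through the cyclic oxocarbenium ion) is driven by distillation, and only the CH2 next to the acetal carbon can lose a proton, so the alkene cannot reach the stereocentre.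

**Step 6**
Reactants: 7 2,4,6-trihydroxyacetophenone
Product: 8 1-[2,4,6-trihydroxy-3-(morpholin-4-ylmethyl)phenyl]ethanone
Conditions: morpholine (1.0 equiv), 37 % aq. CH2O (1.0 equiv), EtOH, 0 °C → rt
Reagents that add atoms: formaldehyde, C=O; morpholine, C1COCCN1
Why: In this Mannich aminomethylation the two free ring positions are equivalent, so only one mono-adduct exists, and one equivalent of iminium ion plus the low solubility of the zwitterion limit a second substitution.

**Step 7**
Reactants: 8 1-[2,4,6-trihydroxy-3-(morpholin-4-ylmethyl)phenyl]ethanone; 6 (R)-3-methyl-2,3-dihydrofuran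
Product: 10 1-[(3R,3aR,9aR)-5,7-dihydroxy-3-methyl-2,3,3a,9a-tetrahydro-4H-furo[2,3-b]chromen-6-yl]ethanone, via ortho-quinone methide 9 (not isolated)
Conditions: 6 (3 equiv), 1,4-dioxane (0.02 M in 8), 100 °C, sealed tube
Reagents that add atoms: none
Why: Heating the zwitterionic Mannich base expels morpholine (retro-Mannich, E1cB-like) and releases methide 9, an electron-poor 1-oxadiene, which the electron-rich enol ether 6 intercepts in an asynchronous inverse-electron-demand hetero-Diels–Alder reaction: C4 of 6 bonds to the exocyclic CH2 and the methide oxygen then closes onto the developing oxocarbenium carbon C5. The closest known reaction type is the thermal capture of methides from phenolic Mannich bases by alkyl-substituted 2,3-dihydrofurans to give furo[2,3-b]chromene acetals and ketals. The single new ring, the dihydropyran, is closed in [4+2] mode and must be cis-fused, because both bonds are made suprafacially to the Z-alkene of a five-membered ring; this fixes C9a relative to C3a. C3a is controlled by the C3 methyl group of 6, which stands on the carbon next to the attacked one and blocks its own face, so that the methide arrives anti and the arylmethyl and methyl groups end up trans (3R,3aR,9aR); endo and exo approaches lead to the same product since the methide terminus carries only hydrogen. Regiochemistry is secured by polarity (nucleophilic β-carbon of the enol ether to the electrophilic CH2), and the symmetry of ring A means that only one methide skeleton can form. The selectivity still needed is chemoselectivity against attack of the free aromatic CH of a second acylphloroglucinol on 9, which excess 6 and high dilution are meant to provide.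

**Step 8**
Reactants: 10 1-[(3R,3aR,9aR)-5,7-dihydroxy-3-methyl-2,3,3a,9a-tetrahydro-4H-furo[2,3-b]chromen-6-yl]ethanone
Product: 11 1-{3-[(2R,3R)-2-(1,3-dithian-2-yl)-4-hydroxy-3-methylbutyl]-2,4,6-trihydroxyphenyl}ethanone
Conditions: HS(CH2)3SH (1.5 equiv), BF3·OEt2 (0.5 equiv), CH2Cl2, −20 → 0 °C
Reagents that add atoms: propane-1,3-dithiol, SCCCS
Why: In this Lewis-acid-catalysed transthioacetalisation the acidic aryl oxygen leaves first and sulfur captures the oxocarbenium and then the thionium ion, and the dithiane does not revert, whereas aqueous acid would only equilibrate the hydroxy aldehyde with the favoured bicyclic acetal; both stereocentres are spectators.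

**Step 9**
Reactants: 11 1-{3-[(2R,3R)-2-(1,3-dithian-2-yl)-4-hydroxy-3-methylbutyl]-2,4,6-trihydroxyphenyl}ethanone
Product: 12 1-{3-[(2R,3R)-2-(1,3-dithian-2-yl)-4-hydroxy-3-methylbutyl]-2-hydroxy-4,6-bis(methoxymethoxy)phenyl}ethanone
Conditions: MOMCl (2.1 equiv), i-Pr2NEt (2.5 equiv), CH2Cl2, 0 °C
Reagents that add atoms: chloromethyl methyl ether, COCCl
Why: In this Williamson-type O-alkylation the acidic phenols react far faster than the neutral alcohol, and the hydroxyl wedged between the acetyl group and the branched side chain keeps the stronger, buttressed hydrogen bond and stays free, as in the partial alkylation of 3-alkylphloroacetophenones.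

**Step 10**
Reactants: 12 1-{3-[(2R,3R)-2-(1,3-dithian-2-yl)-4-hydroxy-3-methylbutyl]-2-hydroxy-4,6-bis(methoxymethoxy)phenyl}ethanone
Product: 13 1-{3-[(2R,3R)-2-(1,3-dithian-2-yl)-3-methyl-4-(triisopropylsilyloxy)butyl]-2-hydroxy-4,6-bis(methoxymethoxy)phenyl}ethanone
Conditions: TIPSCl (1.2 equiv), imidazole, DMF, rt
Reagents that add atoms: triisopropylsilyl chloride, CC(C)[Si](Cl)(C(C)C)C(C)C
Why: Imidazole-promoted silylation with the bulky chloride takes the primary alcohol and not the chelated, flanked phenol, and the TIPS ether should survive the brief acid of step 12 yet fall in the last step; it also prevents re-closure to a bicyclic acetal.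

**Step 11**
Reactants: 13 1-{3-[(2R,3R)-2-(1,3-dithian-2-yl)-3-methyl-4-(triisopropylsilyloxy)butyl]-2-hydroxy-4,6-bis(methoxymethoxy)phenyl}ethanone
Product: 14 (2R,3R)-2-{[3-acetyl-2-hydroxy-4,6-bis(methoxymethoxy)phenyl]methyl}-3-methyl-4-(triisopropylsilyloxy)butanal (open form drawn; may rest as its chroman-2-ol)
Conditions: MeI (10 equiv), CaCO3, MeCN–H2O (9:1), 40 °C
Reagents that add atoms: water, O
Why: Alkylative dithiane hydrolysis (S-methylation, then hydrolysis under CaCO3 buffering) is non-oxidative and near neutral, so the electron-rich arene, the MOM and TIPS groups and the α-stereocentre should be left alone.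

**Step 12**
Reactants: 14 (2R,3R)-2-{[3-acetyl-2-hydroxy-4,6-bis(methoxymethoxy)phenyl]methyl}-3-methyl-4-(triisopropylsilyloxy)butanal
Product: 16 (3S,4R)-3-{[3-acetyl-2-hydroxy-4,6-bis(methoxymethoxy)phenyl]methyl}-4-methyl-5-(triisopropylsilyloxy)pentanal, via methyl enol ether 15 (not isolated)
Conditions: MeOCH2PPh3Cl (3.5 equiv), KOt-Bu (3.3 equiv), THF, 0 °C; 14, −78 → 0 °C; then 0.5 M aq. HCl–THF, 0 °C → rt
Reagents that add atoms: (methoxymethyl)triphenylphosphonium chloride, COC[P+](c1ccccc1)(c1ccccc1)c1ccccc1.[Cl-]; water, O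
Why: This is one-carbon homologation by Wittig methoxymethylenation and enol ether hydrolysis; the first equivalent of ylide makes the phenoxide, which opens any chroman-2-ol and turns the acetyl group into an inert vinylogous carboxylate, and enol ethers hydrolyse far faster than aryl MOM or TIPS ethers (the descriptor becomes S by CIP priorities only).

**Step 13**
Reactants: 16 (3S,4R)-3-{[3-acetyl-2-hydroxy-4,6-bis(methoxymethoxy)phenyl]methyl}-4-methyl-5-(triisopropylsilyloxy)pentanal
Product: 17 1-{2-hydroxy-4,6-bis(methoxymethoxy)-3-[(2R)-5-methyl-2-[(2R)-1-(triisopropylsilyloxy)propan-2-yl]hex-4-enyl]phenyl}ethanone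
Conditions: i-PrPPh3I (3.2 equiv), n-BuLi (3.0 equiv), THF, 0 °C; 16, −78 °C → rt
Reagents that add atoms: isopropyltriphenylphosphonium iodide, CC(C)[P+](c1ccccc1)(c1ccccc1)c1ccccc1.[I-]
Why: Wittig olefination with the non-stabilised isopropylidene ylide completes the prenyl arm; the aldehyde now has a CH2 at its α-position, so no stereocentre is at risk, and the ketone is again masked as the chelated phenoxide.

**Step 14**
Reactants: 17 1-{2-hydroxy-4,6-bis(methoxymethoxy)-3-[(2R)-5-methyl-2-[(2R)-1-(triisopropylsilyloxy)propan-2-yl]hex-4-enyl]phenyl}ethanone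
Product: 19 5,7-bis(methoxymethoxy)-8-{(2R)-5-methyl-2-[(2R)-1-(triisopropylsilyloxy)propan-2-yl]hex-4-enyl}-4H-chromen-4-one, via enaminone 18 (not isolated)
Conditions: Me2NCH(OMe)2 (4 equiv), toluene, 95 °C; evaporate; AcOH (5 equiv), toluene, 60 °C
Reagents that add atoms: N,N-dimethylformamide dimethyl acetal, COC(OC)N(C)C
Why: This is the enaminone route to chromones (condensation at the acetyl CH3, then weak-acid-promoted addition–elimination of the phenol with loss of dimethylamine); only the hydroxyl next to the side chain is free, so ring C closes to the 8-substituted isomer.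

**Step 15**
Reactants: 20 4-bromo-3-methoxyphenol
Product: 21 1-bromo-2-methoxy-4-(methoxymethoxy)benzene
Conditions: MOMCl (1.2 equiv), i-Pr2NEt, CH2Cl2, 0 °C → rt
Reagents that add atoms: chloromethyl methyl ether, COCCl
Why: Williamson-type MOM protection removes the acidic proton before lithiation and matches the ring A protecting groups for one final cleavage.

**Step 16**
Reactants: 21 1-bromo-2-methoxy-4-(methoxymethoxy)benzene
Product: 24 [2-methoxy-4-(methoxymethoxy)phenyl]boronic acid, via aryllithium 22 (not isolated), via lithium aryl(triisopropoxy)borate 23 (not isolated)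
Conditions: n-BuLi (1.05 equiv), THF, −78 °C; B(Oi-Pr)3, −78 °C → rt; aq. NH4Cl
Reagents that add atoms: triisopropyl borate, CC(C)OB(OC(C)C)OC(C)C; water, O
Why: Bromine–lithium exchange outruns directed ortho-metalation at −78 °C, and borylation followed by mild hydrolysis gives the boronic acid without loss of the MOM group.

**Step 17**
Reactants: 19 5,7-bis(methoxymethoxy)-8-{(2R)-5-methyl-2-[(2R)-1-(triisopropylsilyloxy)propan-2-yl]hex-4-enyl}-4H-chromen-4-one; 24 [2-methoxy-4-(methoxymethoxy)phenyl]boronic acid
Product: 25 (2S)-2-[2-methoxy-4-(methoxymethoxy)phenyl]-5,7-bis(methoxymethoxy)-8-{(2R)-5-methyl-2-[(2R)-1-(triisopropylsilyloxy)propan-2-yl]hex-4-enyl}-2,3-dihydro-4H-chromen-4-one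
Conditions: 24 (3 equiv), [Rh(OH)(cod)]2 (2.5 mol %), (S)-(6,6'-dimethoxybiphenyl-2,2'-diyl)bis[bis(3,4,5-trifluorophenyl)phosphane] (5.5 mol %), toluene–H2O (10:1), 30 °C
Reagents that add atoms: none
Why: In this rhodium-catalysed asymmetric 1,4-addition of an arylboronic acid to a chromone (Hayashi–Miyaura reaction) the electron-poor bisphosphine makes the aryl complex of monovalent rhodium reactive enough at low temperature without added base, so the flavanone does not ring-open; the ligand selects the enone face and sets C2 as S, and the remote side-chain centres should have no say.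

**Step 18**
Reactants: 25 (2S)-2-[2-methoxy-4-(methoxymethoxy)phenyl]-5,7-bis(methoxymethoxy)-8-{(2R)-5-methyl-2-[(2R)-1-(triisopropylsilyloxy)propan-2-yl]hex-4-enyl}-2,3-dihydro-4H-chromen-4-one
Product: 26 (2S)-5,7-dihydroxy-2-(4-hydroxy-2-methoxyphenyl)-8-{(2R)-2-[(2R)-1-hydroxypropan-2-yl]-5-methylhex-4-enyl}-2,3-dihydro-4H-chromen-4-one
Conditions: HCl (1.25 M in MeOH), 40 °C
Reagents that add atoms: none
Why: Acid-catalysed transacetalisation of the three aryl MOM ethers and methanolysis of the primary TIPS ether run under one mild set of conditions, which avoids the base-induced ring opening that would scramble C2 and leaves the aryl methyl ether and the trisubstituted alkene intact.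

**Compound list**
1 | methyl (S)-3-hydroxy-2-methylpropanoate | COC(=O)[C@@H](C)CO | starting material
2 | methyl (S)-2-methyl-3-(trityloxy)propanoate | COC(=O)[C@@H](C)COC(c1ccccc1)(c1ccccc1)c1ccccc1 | intermediate
3 | (S)-2-methyl-3-(trityloxy)propanal | O=C[C@@H](C)COC(c1ccccc1)(c1ccccc1)c1ccccc1 | intermediate
4 | (R)-4-methoxy-2-methylbut-3-enyl trityl ether (E/Z mixture) | COC=C[C@@H](C)COC(c1ccccc1)(c1ccccc1)c1ccccc1 | intermediate
5 | (4R)-2-methoxy-4-methyltetrahydrofuran (anomer mixture) | COC1C[C@@H](C)CO1 | intermediate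
6 | (R)-3-methyl-2,3-dihydrofuran | O1C=C[C@@H](C)C1 | intermediate
7 | 2,4,6-trihydroxyacetophenone | CC(=O)c1c(O)cc(O)cc1O | starting material
8 | 1-[2,4,6-trihydroxy-3-(morpholin-4-ylmethyl)phenyl]ethanone | CC(=O)c1c(O)cc(O)c(CN2CCOCC2)c1O | intermediate
9 | 4-acetyl-3,5-dihydroxy-6-methylidenecyclohexa-2,4-dien-1-one (ortho-quinone methide) | CC(=O)C1=C(O)C(=C)C(=O)C=C1O | intermediate
10 | 1-[(3R,3aR,9aR)-5,7-dihydroxy-3-methyl-2,3,3a,9a-tetrahydro-4H-furo[2,3-b]chromen-6-yl]ethanone (cis-fused, CH3 trans to the benzylic CH2) | CC(=O)c1c(O)cc2O[C@H]3OC[C@H](C)[C@H]3Cc2c1O | intermediate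
11 | 1-{3-[(2R,3R)-2-(1,3-dithian-2-yl)-4-hydroxy-3-methylbutyl]-2,4,6-trihydroxyphenyl}ethanone | CC(=O)c1c(O)cc(O)c(C[C@@H](C2SCCCS2)[C@@H](C)CO)c1O | intermediate
12 | 1-{3-[(2R,3R)-2-(1,3-dithian-2-yl)-4-hydroxy-3-methylbutyl]-2-hydroxy-4,6-bis(methoxymethoxy)phenyl}ethanone | CC(=O)c1c(OCOC)cc(OCOC)c(C[C@@H](C2SCCCS2)[C@@H](C)CO)c1O | intermediate
13 | 1-{3-[(2R,3R)-2-(1,3-dithian-2-yl)-3-methyl-4-(triisopropylsilyloxy)butyl]-2-hydroxy-4,6-bis(methoxymethoxy)phenyl}ethanone | CC(=O)c1c(OCOC)cc(OCOC)c(C[C@@H](C2SCCCS2)[C@@H](C)CO[Si](C(C)C)(C(C)C)C(C)C)c1O | intermediate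
14 | (2R,3R)-2-{[3-acetyl-2-hydroxy-4,6-bis(methoxymethoxy)phenyl]methyl}-3-methyl-4-(triisopropylsilyloxy)butanal | CC(=O)c1c(OCOC)cc(OCOC)c(C[C@@H](C=O)[C@@H](C)CO[Si](C(C)C)(C(C)C)C(C)C)c1O | intermediate
15 | 1-{2-hydroxy-3-[(2R)-4-methoxy-2-[(2R)-1-(triisopropylsilyloxy)propan-2-yl]but-3-enyl]-4,6-bis(methoxymethoxy)phenyl}ethanone (E/Z mixture) | CC(=O)c1c(OCOC)cc(OCOC)c(C[C@@H](C=COC)[C@@H](C)CO[Si](C(C)C)(C(C)C)C(C)C)c1O | intermediate
16 | (3S,4R)-3-{[3-acetyl-2-hydroxy-4,6-bis(methoxymethoxy)phenyl]methyl}-4-methyl-5-(triisopropylsilyloxy)pentanal | CC(=O)c1c(OCOC)cc(OCOC)c(C[C@@H](CC=O)[C@@H](C)CO[Si](C(C)C)(C(C)C)C(C)C)c1O | intermediate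
17 | 1-{2-hydroxy-4,6-bis(methoxymethoxy)-3-[(2R)-5-methyl-2-[(2R)-1-(triisopropylsilyloxy)propan-2-yl]hex-4-enyl]phenyl}ethanone | CC(=O)c1c(OCOC)cc(OCOC)c(C[C@@H](CC=C(C)C)[C@@H](C)CO[Si](C(C)C)(C(C)C)C(C)C)c1O | intermediate
18 | (E)-3-(dimethylamino)-1-{2-hydroxy-4,6-bis(methoxymethoxy)-3-[(2R)-5-methyl-2-[(2R)-1-(triisopropylsilyloxy)propan-2-yl]hex-4-enyl]phenyl}prop-2-en-1-one | CN(C)/C=C/C(=O)c1c(OCOC)cc(OCOC)c(C[C@@H](CC=C(C)C)[C@@H](C)CO[Si](C(C)C)(C(C)C)C(C)C)c1O | intermediate
19 | 5,7-bis(methoxymethoxy)-8-{(2R)-5-methyl-2-[(2R)-1-(triisopropylsilyloxy)propan-2-yl]hex-4-enyl}-4H-chromen-4-one | O=c1ccoc2c(C[C@@H](CC=C(C)C)[C@@H](C)CO[Si](C(C)C)(C(C)C)C(C)C)c(OCOC)cc(OCOC)c12 | intermediate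
20 | 4-bromo-3-methoxyphenol | COc1cc(O)ccc1Br | starting material
21 | 1-bromo-2-methoxy-4-(methoxymethoxy)benzene | COCOc1ccc(Br)c(OC)c1 | intermediate
22 | [2-methoxy-4-(methoxymethoxy)phenyl]lithium | [Li]c1ccc(OCOC)cc1OC | intermediate
23 | lithium [2-methoxy-4-(methoxymethoxy)phenyl]triisopropoxyborate | [Li+].COCOc1ccc([B-](OC(C)C)(OC(C)C)OC(C)C)c(OC)c1 | intermediate
24 | [2-methoxy-4-(methoxymethoxy)phenyl]boronic acid | COCOc1ccc(B(O)O)c(OC)c1 | intermediate
25 | (2S)-2-[2-methoxy-4-(methoxymethoxy)phenyl]-5,7-bis(methoxymethoxy)-8-{(2R)-5-methyl-2-[(2R)-1-(triisopropylsilyloxy)propan-2-yl]hex-4-enyl}-2,3-dihydro-4H-chromen-4-one | COc1cc(OCOC)ccc1[C@@H]1CC(=O)c2c(OCOC)cc(OCOC)c(C[C@@H](CC=C(C)C)[C@@H](C)CO[Si](C(C)C)(C(C)C)C(C)C)c2O1 | intermediate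
26 | (2S)-5,7-dihydroxy-2-(4-hydroxy-2-methoxyphenyl)-8-{(2R)-2-[(2R)-1-hydroxypropan-2-yl]-5-methylhex-4-enyl}-2,3-dihydro-4H-chromen-4-one | COc1cc(O)ccc1[C@@H]1CC(=O)c2c(O)cc(O)c(C[C@@H](CC=C(C)C)[C@@H](C)CO)c2O1 | target

**Step count**
- Total steps: 18.
- Longest linear sequence: 15 (steps 1–5, 7–14, 17, 18).

**Steps most likely to fail**

**Step 7.** A single methyl group may discriminate too weakly between the two faces of 6, so that the configuration at C3a is eroded. The fallback sets that centre thermodynamically instead of kinetically.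
- It sets out from 12, carried forward as the epimer mixture.
- The dithiane is removed with the alcohol still free (MeI, CaCO3, aq. MeCN) to give the lactol 1-{2-hydroxy-3-{[(3R,4R)-2-hydroxy-4-methyltetrahydrofuran-3-yl]methyl}-4,6-bis(methoxymethoxy)phenyl}ethanone F1.
- DBU in THF should equilibrate F1 through its open hydroxy aldehyde to the more stable 3,4-trans ring.
- Wittig methoxymethylenation of the lactol with excess ylide should give the hydroxy enol ether 1-{2-hydroxy-3-[(2R)-2-[(2R)-1-hydroxypropan-2-yl]-4-methoxybut-3-enyl]-4,6-bis(methoxymethoxy)phenyl}ethanone F2.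
- Silylation with TIPSCl and imidazole brings the material back to the route at 15, which is hydrolysed as in the second half of step 12.

**Step 17.** Carbometalation of the electron-rich, 8-substituted chromone may be slower than protodeboronation of the ortho-methoxy boronic acid. The fallback builds ring C from a chalcone.
- It sets out from 17 and 21.
- Aryllithium 22, made from 21, is quenched with DMF to give 2-methoxy-4-(methoxymethoxy)benzaldehyde F3.
- Claisen–Schmidt condensation of 17 with F3 (KOH, EtOH) gives the (E)-chalcone F4.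
- Oxa-Michael cyclisation (NaOAc, EtOH, reflux) gives 25 together with its (2R)-epimer F5.
- The two are diastereomers because of the side chain, so they can be separated by chromatography.
- F5 is resubjected to the cyclisation conditions, which re-equilibrate it through F4. The fallback rejoins the route at 25.

**Step 12.** The basic ylide may epimerise the formyl-bearing carbon of 14 before olefination. The fallback replaces both olefinations by an sp3–sp2 coupling.
- It sets out from 14.
- NaBH4 (MeOH–THF, −20 °C) reduces only the aldehyde and gives the alcohol 1-{2-hydroxy-3-[(2R,3R)-2-(hydroxymethyl)-3-methyl-4-(triisopropylsilyloxy)butyl]-4,6-bis(methoxymethoxy)phenyl}ethanone F6.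
- I2, PPh3 and imidazole give the iodide 1-{2-hydroxy-3-[(2R,3R)-2-(iodomethyl)-3-methyl-4-(triisopropylsilyloxy)butyl]-4,6-bis(methoxymethoxy)phenyl}ethanone F7.
- Substitution with excess LiCu(CH=CMe2)2 (Et2O, −30 → 0 °C; one equivalent is spent on the phenol) installs the 2-methylpropenyl group. The fallback rejoins the route at 17.

**Further compounds**
F1 | step 7 | 1-{2-hydroxy-3-{[(3R,4R)-2-hydroxy-4-methyltetrahydrofuran-3-yl]methyl}-4,6-bis(methoxymethoxy)phenyl}ethanone | CC(=O)c1c(OCOC)cc(OCOC)c(C[C@H]2C(O)OC[C@@H]2C)c1O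
F2 | step 7 | 1-{2-hydroxy-3-[(2R)-2-[(2R)-1-hydroxypropan-2-yl]-4-methoxybut-3-enyl]-4,6-bis(methoxymethoxy)phenyl}ethanone | CC(=O)c1c(OCOC)cc(OCOC)c(C[C@@H](C=COC)[C@@H](C)CO)c1O
F3 | step 17 | 2-methoxy-4-(methoxymethoxy)benzaldehyde | COCOc1ccc(C=O)c(OC)c1
F4 | step 17 | (E)-1-{2-hydroxy-4,6-bis(methoxymethoxy)-3-[(2R)-5-methyl-2-[(2R)-1-(triisopropylsilyloxy)propan-2-yl]hex-4-enyl]phenyl}-3-[2-methoxy-4-(methoxymethoxy)phenyl]prop-2-en-1-one | COCOc1ccc(/C=C/C(=O)c2c(O)c(C[C@@H](CC=C(C)C)[C@@H](C)CO[Si](C(C)C)(C(C)C)C(C)C)c(OCOC)cc2OCOC)c(OC)c1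
F5 | step 17 | (2R)-epimer of 25 | COc1cc(OCOC)ccc1[C@H]1CC(=O)c2c(OCOC)cc(OCOC)c(C[C@@H](CC=C(C)C)[C@@H](C)CO[Si](C(C)C)(C(C)C)C(C)C)c2O1
F6 | step 12 | 1-{2-hydroxy-3-[(2R,3R)-2-(hydroxymethyl)-3-methyl-4-(triisopropylsilyloxy)butyl]-4,6-bis(methoxymethoxy)phenyl}ethanone | CC(=O)c1c(OCOC)cc(OCOC)c(C[C@@H](CO)[C@@H](C)CO[Si](C(C)C)(C(C)C)C(C)C)c1O
F7 | step 12 | 1-{2-hydroxy-3-[(2R,3R)-2-(iodomethyl)-3-methyl-4-(triisopropylsilyloxy)butyl]-4,6-bis(methoxymethoxy)phenyl}ethanone | CC(=O)c1c(OCOC)cc(OCOC)c(C[C@@H](CI)[C@@H](C)CO[Si](C(C)C)(C(C)C)C(C)C)c1O
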